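The earlier runs and the new flask are simulated for substances that don't exist; scatter was added.

Target forms from starting material and reagent one to one, so the share of starting material left, f, also gives the reagent left, and starting material is the limiting reagent in Saturday's flask.

| flask | starting material | reagent | free catalyst | time |
|---|---|---|---|---|
| Sunday's | 0.0500 M | 0.0600 M | 2.50 × 10⁻⁴ M |  |
| Thursday's | 0.0500 M | 0.0600 M | 1.30 × 10⁻⁴ M |  |
| Friday's | 0.0500 M | 0.120 M | 2.50 × 10⁻⁴ M |  |
| Saturday's | 0.0250 M | 0.0600 M | 8.20 × 10⁻⁵ M | 31 min |

- Sunday's run (time / min: [starting material] / M): 2.4: 0.0351; 7.2: 0.0232; 14: 0.0169; 22: 0.0129; 31: 0.0103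
- Thursday's run (time / min: [starting material] / M): 2.4: 0.0387; 7.2: 0.0287; 14: 0.0207; 22: 0.0165; 31: 0.0129
- Friday's run (time / min: [starting material] / M): 2.4: 0.0259; 7.2: 0.0131; 14: 0.0072; 22: 0.0039; 31: 0.0024

(each reading ± 3 × 10⁻⁴ M)

* order of the initial rate in [reagent], near the charge of the Sunday's run, the rate being that where two percent of its starting material are target
* order of the initial rate in [free catalyst], near the charge of the Sunday's run, the rate being that where two percent of its starting material are target
* starting material in the Saturday's run at 31 min, as a share of the starting material charged

- Overall: starting material + reagent -> target, with free catalyst as catalyst.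
- Constant volume, constant temperature.
- An order is taken over about fifteen percent of the charge, up and down.

For a rate first order in each partner, one quantity removes the emptying of both from f: the logarithm of reagent per starting material now over the same ratio at the charge, divided by the reagent's excess in M. Call it the clock; it is the rate constant summed over time.

At 31 min, Sunday's flask has f = 20.6% and reads 49.6 M⁻¹. Thursday's flask has f = 25.8% and reads 39.2 M⁻¹. Thursday's catalyst charge is 0.520 of Sunday's, yet its clock is 0.790 of Sunday's, so part of the clock does not follow the catalyst.

Friday's flask, with more reagent, reads 36.2 M⁻¹, less than Sunday's at the same catalyst, so the line is drawn through the two flasks that share Saturday's reagent charge. Its slope is 87100 M⁻², and at zero catalyst it reads 27.8 M⁻¹.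

So Saturday's flask reads 35.0 M⁻¹: its clock at 31 min, background plus slope times catalyst charge. Inverted, that clock gives my reckoning of f = 19.5%.

The forecast differs, with 17% left (range 13% to 23%) and orders 0.97 in reagent and 0.6 in free catalyst, on a reading of “product inhibition with about first order in reagent”.

The simulation gives 20.2% left in Saturday's flask, with orders 1.0 and 0.71.

    free catalyst + starting material + reagent → target + free catalyst (9180 M⁻² min⁻¹)
    free catalyst + reagent → spent catalyst + reagent (2.904 M⁻¹ min⁻¹)
    starting material + reagent → target (0.9420 M⁻¹ min⁻¹)

The main reason for Saturday's conversion is the direct conversion of starting material and reagent, the uncatalysed background. With the conversion of starting material and reagent into target taken away, the order in free catalyst goes from 0.71 to 1.0. On the clock, reckoned at 35.0 M⁻¹ for Saturday's flask, its 20.2% reads 34.1 M⁻¹; without that step Saturday's flask leaves 77.3%, which reads 4.52 M⁻¹, a difference of 29.6 M⁻¹.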